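The route disconnects ring A (C7–O–C9'–C8'–C8) at both C–O bonds and keeps the C7–C8 bond as an exocyclic C8=C7 alkene on ring B. The feature used is that H8 and the ring A oxygen on C7 are related as a syn adduct across C7–C8. Hydroboration of the E-benzylidene anti to the C9' arm, oxidation with retention and attack of the C7 alkoxide on the C9' mesylate set C7 (aryl endo) and C8 (cis fusion) and close ring A in one operation. The precursor is a 2,3-trans 2-aryl-3-(mesyloxymethyl)-4-(E)-benzylidene tetrahydrofuran with benzyl and TIPS ethers on the two phenols.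

Key step: step 8

Remark on numbering and configuration: lignan numbering is used (ring A = C7, O, C9', C8', C8; ring B = C7', O, C9, C8, C8'); the target is 7R,8R,7'S,8'R (furofuran numbering 1R,3aR,4S,6aR), with the free-phenol aryl endo on C7 and the prenyloxyaryl exo on C7'.
Remark on supply: 4-(benzyloxy)-3-methoxybenzaldehyde, 4-iodo-2-methoxyphenol, vinylmagnesium bromide, propargyl bromide, prenyl bromide and D-(−)-diisopropyl tartrate are taken as purchasable.

Step 1
Reactants: 1 4-(benzyloxy)-3-methoxybenzaldehyde; 2 vinylmagnesium bromide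
Product: 3 rac-1-[4-(benzyloxy)-3-methoxyphenyl]prop-2-en-1-ol
Conditions: THF, −78 to 0 °C; then aq NH4Cl
Reagents that add atoms: none
Why: Grignard 1,2-addition of the vinyl nucleophile to the non-enolisable aryl aldehyde should give the secondary allylic alcohol cleanly as a racemate, whose carbinol carbon (future C7') is resolved in step 2.

Step 2
Reactants: 3 rac-1-[4-(benzyloxy)-3-methoxyphenyl]prop-2-en-1-ol
Product: 4 (R)-[4-(benzyloxy)-3-methoxyphenyl][(S)-oxiran-2-yl]methanol (erythro)
Conditions: Ti(OiPr)4 (1.0 equiv), D-(−)-DIPT (1.2 equiv), TBHP (0.45 equiv, anhydrous), 4 Å MS, CH2Cl2, −20 °C; then aq tartaric acid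
Reagents that add atoms: tert-butyl hydroperoxide, CC(C)(C)OO
Why: Sharpless kinetic resolution by asymmetric epoxidation: with D-(−)-DIPT the (S)-carbinol is the fast-reacting enantiomer and is epoxidised erythro-selectively through the hydroxyl-bound titanium tartrate peroxide, so that with less than half an equivalent of peroxide the epoxy alcohol carries the carbinol configuration needed for C7' (R here by priority change, later 7'S) while the (R)-alcohol stays behind; the oxirane centre need not be pure because it becomes a radical in step 6.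

Step 3
Reactants: 4 (R)-[4-(benzyloxy)-3-methoxyphenyl][(S)-oxiran-2-yl]methanol; 5 propargyl bromide
Product: 6 (S)-2-{(R)-[4-(benzyloxy)-3-methoxyphenyl](prop-2-yn-1-yloxy)methyl}oxirane
Conditions: NaH (1.2 equiv), Bu4NI (cat.), THF, −10 to 0 °C (bromide present before NaH is added)
Reagents that add atoms: none
Why: Williamson etherification: the sodium alkoxide is formed in the presence of the reactive propargylic bromide at low temperature in an aprotic solvent, so O-alkylation should outrun Payne migration of the oxirane, and the carbinol centre is not touched.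

Step 4
Reactants: 7 4-iodo-2-methoxyphenol
Product: 8 (4-iodo-2-methoxyphenoxy)tri(propan-2-yl)silane
Conditions: TIPSCl, imidazole, DMF, rt
Reagents that add atoms: chlorotri(propan-2-yl)silane (TIPSCl), CC(C)[Si](Cl)(C(C)C)C(C)C
Why: Imidazole-promoted silylation of the phenol gives a TIPS ether, the aryl silyl ether with the best tolerance of base, which masks the acidic OH during cross-coupling, mesylation and borane treatment and is later removed by fluoride without acid.

Step 5
Reactants: 6 (S)-2-{(R)-[4-(benzyloxy)-3-methoxyphenyl](prop-2-yn-1-yloxy)methyl}oxirane; 8 (4-iodo-2-methoxyphenoxy)tri(propan-2-yl)silane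
Product: 9 (S)-2-{(R)-[4-(benzyloxy)-3-methoxyphenyl]({3-[3-methoxy-4-(triisopropylsilyloxy)phenyl]prop-2-yn-1-yl}oxy)methyl}oxirane
Conditions: PdCl2(PPh3)2 (3 mol %), CuI (5 mol %), Et3N, THF, rt, degassed
Reagents that add atoms: none
Why: Sonogashira coupling (oxidative addition of zerovalent palladium into the aryl iodide, copper acetylide transmetalation, reductive elimination) joins the two halves at room temperature under amine base, conditions that leave the oxirane, the propargylic benzylic ether and both phenol ethers intact; coupling after the etherification means that the aryl silyl ether never meets an alkoxide.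

Step 6
Reactants: 9 (S)-2-{(R)-[4-(benzyloxy)-3-methoxyphenyl]({3-[3-methoxy-4-(triisopropylsilyloxy)phenyl]prop-2-yn-1-yl}oxy)methyl}oxirane
Product: 10 [(2S,3R,4E)-2-[4-(benzyloxy)-3-methoxyphenyl]-4-{[3-methoxy-4-(triisopropylsilyloxy)phenyl]methylidene}oxolan-3-yl]methanol
Conditions: Cp2TiCl2 (2.5 equiv), Zn dust, THF, rt (green Cp2TiCl solution added slowly to 9); then aq NaH2PO4
Reagents that add atoms: none
Why: Nugent–RajanBabu reductive epoxide opening: Cp2TiCl (trivalent titanium) cleaves the oxirane by single-electron transfer to the more substituted C8' radical, which closes 5-exo-dig onto the aryl alkyne through a transition state that keeps the C7' aryl and the titanoxymethyl arm trans (8'R), and the linear α-aryl vinyl radical so formed is quenched (hydrogen atom from THF, or capture by a second Cp2TiCl and protonolysis) from the open C9 side, which leaves the aryl cis to C8' (E).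

Step 7
Reactants: 10 [(2S,3R,4E)-2-[4-(benzyloxy)-3-methoxyphenyl]-4-{[3-methoxy-4-(triisopropylsilyloxy)phenyl]methylidene}oxolan-3-yl]methanol
Product: 11 [(2S,3R,4E)-2-[4-(benzyloxy)-3-methoxyphenyl]-4-{[3-methoxy-4-(triisopropylsilyloxy)phenyl]methylidene}oxolan-3-yl]methyl methanesulfonate
Conditions: MsCl, Et3N, CH2Cl2, 0 °C
Reagents that add atoms: methanesulfonyl chloride, CS(=O)(=O)Cl
Why: Sulfonylation of the primary alcohol through the sulfene from MsCl and Et3N installs the leaving group at C9' and at the same time removes the free hydroxyl, which as an alkoxyborane could otherwise deliver hydride to the alkene from the arm's own face.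

Step 8
Reactants: 11 [(2S,3R,4E)-2-[4-(benzyloxy)-3-methoxyphenyl]-4-{[3-methoxy-4-(triisopropylsilyloxy)phenyl]methylidene}oxolan-3-yl]methyl methanesulfonate
Product: 14 (1R,3aR,4S,6aR)-4-[4-(benzyloxy)-3-methoxyphenyl]-1-[3-methoxy-4-(triisopropylsilyloxy)phenyl]tetrahydro-1H,3H-furo[3,4-c]furan (7R,8R,7'S,8'R), via benzylic C7 monoalkylborane 12 (not isolated), via C7-hydroxy C9'-mesylate 13 (not isolated)
Conditions: BH3·SMe2 (3 equiv), THF, 0 °C to rt; then 3 M aq NaOH, 30% H2O2, 0 °C to rt (to 40 °C if 13 persists)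
Reagents that add atoms: hydrogen peroxide, OO (oxygen on C7); borane–dimethyl sulfide, C[S+](C)[BH3-] (boron of 12, only hydrogen in 14)
Why: BH3 adds across C8=C7 in a concerted four-centre syn fashion with boron on the less substituted benzylic CH (C7) and hydrogen on the fully substituted C8; hydroperoxide then triggers the 1,2-shift of C7 from boron to oxygen with retention, and the C7 alkoxide of 13 displaces the primary mesylate. The closest known reaction type is hydroboration–oxidation of a trisubstituted benzylidene alkene followed by Williamson cycloetherification of a 4-hydroxy sulfonate. Ring A (C7–O–C9'–C8'–C8) closes 5-exo-tet by SN2 at primary C9', so no bond at a stereocentre is broken in the closure. C8 is controlled by the C8' mesyloxymethyl arm, which allylic 1,3-strain with the cis aryl holds roughly perpendicular to the alkene plane, so hydrogen enters anti to it and C7 ends cis to C9' (8R, cis ring fusion); C7 is controlled by the E geometry, because syn addition and retentive oxidation turn "aryl cis to C8'" into 7R with the aryl endo. The step needs regioselectivity (boron at C7, secured by CH versus fully substituted C8), face selectivity (secured by the C8' arm, whose oxygen is sulfonylated so that no O–B tether can deliver hydride from the arm's own face) and chemoselectivity (sulfonate, benzyl and TIPS ethers are inert to BH3, and the intramolecular closure outruns hydrolysis of the mesylate).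

Step 9
Reactants: 14 (1R,3aR,4S,6aR)-4-[4-(benzyloxy)-3-methoxyphenyl]-1-[3-methoxy-4-(triisopropylsilyloxy)phenyl]tetrahydro-1H,3H-furo[3,4-c]furan
Product: 15 2-methoxy-4-[(1S,3aR,4R,6aR)-4-[3-methoxy-4-(triisopropylsilyloxy)phenyl]tetrahydro-1H,3H-furo[3,4-c]furan-1-yl]phenol (7R,8R,7'S,8'R; phenol on the C7' aryl)
Conditions: H2 (1 atm), 10% Pd/C, EtOAc, rt, stopped at full conversion
Reagents that add atoms: none
Why: Heterogeneous hydrogenolysis cleaves the aryl benzyl ether much faster than the two dialkyl benzylic C–O bonds of the furofuran in neutral ethyl acetate at 1 atm, so stopping at full conversion should free only the C7' aryl phenol, with the TIPS ether and all four stereocentres untouched.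

Step 10
Reactants: 15 C7'-aryl phenol with TIPS ether on the C7 aryl; 16 prenyl bromide
Product: 17 (1R,3aR,4S,6aR)-1-[3-methoxy-4-(triisopropylsilyloxy)phenyl]-4-{3-methoxy-4-[(3-methylbut-2-en-1-yl)oxy]phenyl}tetrahydro-1H,3H-furo[3,4-c]furan
Conditions: K2CO3, acetone, rt to 40 °C
Reagents that add atoms: none
Why: Williamson O-alkylation: the only free phenol is deprotonated by carbonate and attacks the primary allylic bromide by SN2, under conditions too mild to cleave the aryl TIPS ether or to disturb the benzylic ether stereocentres.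

Step 11
Reactants: 17 (1R,3aR,4S,6aR)-1-[3-methoxy-4-(triisopropylsilyloxy)phenyl]-4-{3-methoxy-4-[(3-methylbut-2-en-1-yl)oxy]phenyl}tetrahydro-1H,3H-furo[3,4-c]furan
Product: 18 2-methoxy-4-[(1R,3aR,4S,6aR)-4-{3-methoxy-4-[(3-methylbut-2-en-1-yl)oxy]phenyl}tetrahydro-1H,3H-furo[3,4-c]furan-1-yl]phenol (target)
Conditions: TBAF, AcOH (1:1), THF, 0 °C
Reagents that add atoms: none
Why: Fluoride attacks silicon (strong Si–F bond) and releases the phenoxide, which acetic acid protonates, so the endo C7 aryl ether, which would epimerise through a benzylic cation under acid, and the acid-labile prenyl ether are never exposed to acid.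

Compound list
1 | 4-(benzyloxy)-3-methoxybenzaldehyde | O=Cc1ccc(OCc2ccccc2)c(OC)c1 | starting material
2 | vinylmagnesium bromide | C=C[Mg]Br | starting material
3 | rac-1-[4-(benzyloxy)-3-methoxyphenyl]prop-2-en-1-ol | C=CC(O)c1ccc(OCc2ccccc2)c(OC)c1 | intermediate
4 | (R)-[4-(benzyloxy)-3-methoxyphenyl][(S)-oxiran-2-yl]methanol | O[C@H](c1ccc(OCc2ccccc2)c(OC)c1)[C@@H]1CO1 | intermediate
5 | propargyl bromide (3-bromoprop-1-yne) | C#CCBr | starting material
6 | (S)-2-{(R)-[4-(benzyloxy)-3-methoxyphenyl](prop-2-yn-1-yloxy)methyl}oxirane | C#CCO[C@H](c1ccc(OCc2ccccc2)c(OC)c1)[C@@H]1CO1 | intermediate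
7 | 4-iodo-2-methoxyphenol | COc1cc(I)ccc1O | starting material
8 | (4-iodo-2-methoxyphenoxy)tri(propan-2-yl)silane | COc1cc(I)ccc1O[Si](C(C)C)(C(C)C)C(C)C | intermediate
9 | (S)-2-{(R)-[4-(benzyloxy)-3-methoxyphenyl]({3-[3-methoxy-4-(triisopropylsilyloxy)phenyl]prop-2-yn-1-yl}oxy)methyl}oxirane | COc1cc(C#CCO[C@H](c2ccc(OCc3ccccc3)c(OC)c2)[C@@H]2CO2)ccc1O[Si](C(C)C)(C(C)C)C(C)C | intermediate
10 | [(2S,3R,4E)-2-[4-(benzyloxy)-3-methoxyphenyl]-4-{[3-methoxy-4-(triisopropylsilyloxy)phenyl]methylidene}oxolan-3-yl]methanol | OC[C@@H]1[C@@H](c2ccc(OCc3ccccc3)c(OC)c2)OC/C1=C/c1ccc(O[Si](C(C)C)(C(C)C)C(C)C)c(OC)c1 | intermediate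
11 | [(2S,3R,4E)-2-[4-(benzyloxy)-3-methoxyphenyl]-4-{[3-methoxy-4-(triisopropylsilyloxy)phenyl]methylidene}oxolan-3-yl]methyl methanesulfonate | CS(=O)(=O)OC[C@@H]1[C@@H](c2ccc(OCc3ccccc3)c(OC)c2)OC/C1=C/c1ccc(O[Si](C(C)C)(C(C)C)C(C)C)c(OC)c1 | intermediate
12 | benzylic C7 monoalkylborane: mesylate 11 with H on C8 and BH2 on C7, both added to the face anti to the C9' arm | CS(=O)(=O)OC[C@@H]1[C@@H](c2ccc(OCc3ccccc3)c(OC)c2)OC[C@@H]1[C@@H](B)c1ccc(O[Si](C(C)C)(C(C)C)C(C)C)c(OC)c1 | intermediate (not isolated)
13 | [(2S,3R,4R)-2-[4-(benzyloxy)-3-methoxyphenyl]-4-{(R)-hydroxy[3-methoxy-4-(triisopropylsilyloxy)phenyl]methyl}oxolan-3-yl]methyl methanesulfonate | CS(=O)(=O)OC[C@@H]1[C@@H](c2ccc(OCc3ccccc3)c(OC)c2)OC[C@@H]1[C@@H](O)c1ccc(O[Si](C(C)C)(C(C)C)C(C)C)c(OC)c1 | intermediate (not isolated)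
14 | (1R,3aR,4S,6aR)-4-[4-(benzyloxy)-3-methoxyphenyl]-1-[3-methoxy-4-(triisopropylsilyloxy)phenyl]tetrahydro-1H,3H-furo[3,4-c]furan | COc1cc([C@@H]2OC[C@H]3[C@@H]2CO[C@@H]3c2ccc(OCc3ccccc3)c(OC)c2)ccc1O[Si](C(C)C)(C(C)C)C(C)C | intermediate
15 | 2-methoxy-4-[(1S,3aR,4R,6aR)-4-[3-methoxy-4-(triisopropylsilyloxy)phenyl]tetrahydro-1H,3H-furo[3,4-c]furan-1-yl]phenol | COc1cc([C@@H]2OC[C@H]3[C@@H]2CO[C@@H]3c2ccc(O)c(OC)c2)ccc1O[Si](C(C)C)(C(C)C)C(C)C | intermediate
16 | prenyl bromide (1-bromo-3-methylbut-2-ene) | CC(C)=CCBr | starting material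
17 | (1R,3aR,4S,6aR)-1-[3-methoxy-4-(triisopropylsilyloxy)phenyl]-4-{3-methoxy-4-[(3-methylbut-2-en-1-yl)oxy]phenyl}tetrahydro-1H,3H-furo[3,4-c]furan | COc1cc([C@@H]2OC[C@H]3[C@@H]2CO[C@@H]3c2ccc(OCC=C(C)C)c(OC)c2)ccc1O[Si](C(C)C)(C(C)C)C(C)C | intermediate
18 | 2-methoxy-4-[(1R,3aR,4S,6aR)-4-{3-methoxy-4-[(3-methylbut-2-en-1-yl)oxy]phenyl}tetrahydro-1H,3H-furo[3,4-c]furan-1-yl]phenol | COc1cc([C@@H]2OC[C@H]3[C@@H]2CO[C@@H]3c2ccc(OCC=C(C)C)c(OC)c2)ccc1O | target

Total step count: 11. Longest linear sequence: 10 steps (1 → 3 → 4 → 6 → 9 → 10 → 11 → 14 → 15 → 17 → 18); step 4 is a one-step side branch.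

Steps most likely to fail

Step 8. Three processes can go wrong:
- The B–H addition may lose face discrimination; hydride delivered syn to the C9' arm gives the 7S,8S diastereomer, which cannot close ring A.
- Part of the boron may go to C8, where β-alkoxy elimination would open ring B.
- The sulfonate may be lost to hydroxide or hydroperoxide before the C7 alkoxide exists.

The fallback separates these events and sets out from 10. Acylation (PivCl, pyridine, DMAP, CH2Cl2) gives the C9' pivalate F1, whose larger, base-stable arm should shield its face better. BH3·SMe2 in THF followed by buffered oxidation with NaBO3·4H2O should give the C7 carbinol pivalate F2, which is purified from any C7 or C8 isomer by chromatography. DIBAL-H (CH2Cl2, −78 °C) removes the ester and gives the C7,C9' diol F3. Primary-selective sulfonylation (MsCl, 2,4,6-collidine, CH2Cl2, −20 °C) then gives 13, where the route is rejoined; NaH in THF at 0 °C closes it to 14 with C7 untouched.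

Step 6. The β-titanoxy radical may be reduced by a second Cp2TiCl and eliminate to the deoxygenated allyl ether before it cyclises, and the vinyl radical may be quenched without full geometric control. The fallback makes the same C8' radical without a metal that can eliminate and sets out from 9. Opening of the oxirane at its CH2 terminus with benzoic acid (Bu4NBr cat., MeCN, 80 °C) gives the secondary alcohol benzoate F4. Phenyl chlorothionoformate (pyridine, DMAP, CH2Cl2) converts it into the O-phenyl thionocarbonate F5. Slow addition of Bu3SnH with AIBN in toluene at 80 °C (Barton–McCombie-type C–O homolysis, 5-exo-dig closure, hydrogen transfer from the bulky stannane on the open C9 side) should give the cyclised E-benzylidene benzoate F6. DIBAL-H (CH2Cl2, −78 °C) frees the alcohol and the route is rejoined at 10.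

Step 2. The rate difference between the two carbinol enantiomers may be too small; the epoxy alcohol is the product of the fast enantiomer, so its enantiomeric purity cannot be raised by pushing conversion. The electron-rich benzylic epoxy alcohol may also suffer on long contact with the titanium alkoxide. The fallback sets out from 3 and resolves with an enzyme. A lipase (Novozym 435 or Amano lipase PS, vinyl acetate, MTBE, 30 °C), run past half conversion, acetylates the (R)-alcohol to (R)-1-[4-(benzyloxy)-3-methoxyphenyl]prop-2-en-1-yl acetate F8 and leaves (S)-1-[4-(benzyloxy)-3-methoxyphenyl]prop-2-en-1-ol F7 in high enantiomeric purity. F7 is then epoxidised under matched Sharpless conditions (Ti(OiPr)4, D-(−)-DIPT, TBHP, 4 Å MS, CH2Cl2, −20 °C), now a fast diastereoselective reaction of a single enantiomer, and the route is rejoined at 4.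

Further compounds
F1 | step 8 | [(2S,3R,4E)-2-[4-(benzyloxy)-3-methoxyphenyl]-4-{[3-methoxy-4-(triisopropylsilyloxy)phenyl]methylidene}oxolan-3-yl]methyl 2,2-dimethylpropanoate | CC(C)(C)C(=O)OC[C@@H]1[C@@H](c2ccc(OCc3ccccc3)c(OC)c2)OC/C1=C/c1ccc(O[Si](C(C)C)(C(C)C)C(C)C)c(OC)c1
F2 | step 8 | [(2S,3R,4R)-2-[4-(benzyloxy)-3-methoxyphenyl]-4-{(R)-hydroxy[3-methoxy-4-(triisopropylsilyloxy)phenyl]methyl}oxolan-3-yl]methyl 2,2-dimethylpropanoate | CC(C)(C)C(=O)OC[C@@H]1[C@@H](c2ccc(OCc3ccccc3)c(OC)c2)OC[C@@H]1[C@@H](O)c1ccc(O[Si](C(C)C)(C(C)C)C(C)C)c(OC)c1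
F3 | step 8 | (R)-[(3R,4R,5S)-5-[4-(benzyloxy)-3-methoxyphenyl]-4-(hydroxymethyl)oxolan-3-yl][3-methoxy-4-(triisopropylsilyloxy)phenyl]methanol | OC[C@@H]1[C@@H](c2ccc(OCc3ccccc3)c(OC)c2)OC[C@@H]1[C@@H](O)c1ccc(O[Si](C(C)C)(C(C)C)C(C)C)c(OC)c1
F4 | step 6 | (2S,3R)-3-[4-(benzyloxy)-3-methoxyphenyl]-2-hydroxy-3-({3-[3-methoxy-4-(triisopropylsilyloxy)phenyl]prop-2-yn-1-yl}oxy)propyl benzoate | COc1cc(C#CCO[C@H](c2ccc(OCc3ccccc3)c(OC)c2)[C@@H](O)COC(=O)c2ccccc2)ccc1O[Si](C(C)C)(C(C)C)C(C)C
F5 | step 6 | (2S,3R)-3-[4-(benzyloxy)-3-methoxyphenyl]-3-({3-[3-methoxy-4-(triisopropylsilyloxy)phenyl]prop-2-yn-1-yl}oxy)-2-[(phenoxycarbonothioyl)oxy]propyl benzoate | COc1cc(C#CCO[C@H](c2ccc(OCc3ccccc3)c(OC)c2)[C@@H](OC(=S)Oc2ccccc2)COC(=O)c2ccccc2)ccc1O[Si](C(C)C)(C(C)C)C(C)C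
F6 | step 6 | [(2S,3R,4E)-2-[4-(benzyloxy)-3-methoxyphenyl]-4-{[3-methoxy-4-(triisopropylsilyloxy)phenyl]methylidene}oxolan-3-yl]methyl benzoate | O=C(OC[C@@H]1[C@@H](c2ccc(OCc3ccccc3)c(OC)c2)OC/C1=C/c1ccc(O[Si](C(C)C)(C(C)C)C(C)C)c(OC)c1)c1ccccc1
F7 | step 2 | (S)-1-[4-(benzyloxy)-3-methoxyphenyl]prop-2-en-1-ol | C=C[C@H](O)c1ccc(OCc2ccccc2)c(OC)c1
F8 | step 2 | (R)-1-[4-(benzyloxy)-3-methoxyphenyl]prop-2-en-1-yl acetate | C=C[C@@H](OC(C)=O)c1ccc(OCc2ccccc2)c(OC)c1
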